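**Plan**

1. Retrosynthetic cuts (carotenoid numbering throughout): the O–S bond of the 3-sulfate; the C7=C8 and C7'=C8' alkenes, leaving the C20 dialdehyde of crocetin and two copies of one C10 ring phosphonium salt; in that ring the C1–C6 bond; in the open chain the C3–C4 bond.
2. Enabling feature: each end ring is a cyclised geranyl unit in which the gem-dimethyl carbon C1 is bonded to C6 of the C5=C6 ring alkene and has the C2 carbinol as neighbour. C1–C6 can therefore be made from a C1 radical released from a C1–C2 epoxide whose oxygen stays on C2.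
3. Forward order: a vinylogous aldol builds the C10 chain; epoxidation and protecting-group steps give the epoxy geranyl acetate; the radical cyclisation closes the only ring type (used for both ends); the alkene is moved to C5=C6; a double Wittig reaction joins C10 + C20 + C10.
4. Stereochemistry: C3 comes from the catalyst-controlled vinylogous Mukaiyama aldol. C2 comes from hydroxyl-directed threo epoxidation and is retained through the radical opening. The C6 centre made in the cyclisation is transient. Chain geometry comes from crocetin and an equilibrated E-olefination.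
5. Endgame: the C2-symmetric 2,2'-bis-silyl 3,3'-diol has two equivalent free hydroxyls, so one-sided sulfation gives a single monosulfate; fluoride then frees the remaining hydroxyls.

Key step: step 7

Assumption: the target is drawn as the hydrogen sulfate; such a monoester is a strong acid that would be isolated and stored as its sodium salt, so compounds 24 and 25 are written in the protonated notation of the target.

**Route**

Step 1
Reactants: 1 ethyl 3-methylbut-2-enoate
Product: 2 tert-butyl[(1-ethoxy-3-methylbuta-1,3-dien-1-yl)oxy]dimethylsilane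
Conditions: LiN(i-Pr)2, THF/DMPU, −78 °C; TBSCl, −78 °C → rt; distillation
Reagents that add atoms: tert-butylchlorodimethylsilane, CC(C)(C)[Si](C)(C)Cl
Why: Kinetic γ-deprotonation of the β,β-dimethylacrylate gives the extended lithium dienolate, which the silyl chloride traps on oxygen to give the silyl ketene acetal needed for a vinylogous Mukaiyama aldol reaction.

Step 2
Reactants: 2 tert-butyl[(1-ethoxy-3-methylbuta-1,3-dien-1-yl)oxy]dimethylsilane; 3 3-methylbut-2-enal (prenal)
Product: 4 ethyl (2E,5R)-5-hydroxy-3,7-dimethylocta-2,6-dienoate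
Conditions: SiCl4 (1.1 equiv), (R,R)-bisphosphoramide (two N,N'-dimethyl-1,1'-binaphthyl-2,2'-diamine phosphoramide units joined by a pentane-1,5-diyl bis(N-methylamino) tether, 5 mol %), i-Pr2NEt (10 mol %), CH2Cl2, −78 °C; aq. NaHCO3
Reagents that add atoms: none
Why: In this catalytic enantioselective vinylogous Mukaiyama aldol reaction the phosphoramide-bound chlorosilyl cation activates prenal and the dienolate attacks through its unhindered γ-carbon in a 1,2-sense; the catalyst enantiomer is the one that exposes the Re face of the aldehyde (taken to be (R,R), otherwise its antipode is used), which sets the carbinol centre (later C3) as R and should give the (2E)-enoate, any (2Z) isomer showing up as a separable dihydropyranone.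

Step 3
Reactants: 4 ethyl (2E,5R)-5-hydroxy-3,7-dimethylocta-2,6-dienoate
Product: 5 ethyl (2E,5R)-5-[(2S)-3,3-dimethyloxiran-2-yl]-5-hydroxy-3-methylpent-2-enoate
Conditions: m-CPBA, NaHCO3, CH2Cl2, −20 → 0 °C
Reagents that add atoms: 3-chloroperoxybenzoic acid, OOC(=O)c1cccc(Cl)c1
Why: Hydroxyl-directed peracid epoxidation attacks only the electron-rich trisubstituted alkene (the enoate is inert), and allylic 1,3-strain between the cis methyl group and the carbinol substituents fixes the conformer with the carbinol hydrogen in the alkene plane, so the hydrogen-bonded peracid should deliver oxygen to give the threo epoxy alcohol and set the epoxide carbon (later C2).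

Step 4
Reactants: 5 ethyl (2E,5R)-5-[(2S)-3,3-dimethyloxiran-2-yl]-5-hydroxy-3-methylpent-2-enoate
Product: 6 ethyl (2E,5R)-5-[(2S)-3,3-dimethyloxiran-2-yl]-3-methyl-5-(triethylsilyloxy)pent-2-enoate
Conditions: TESCl, imidazole, CH2Cl2, 0 °C
Reagents that add atoms: chlorotriethylsilane, CC[Si](Cl)(CC)CC
Why: Silylation of the secondary alcohol under weakly basic conditions generates no free alkoxide, so epoxide migration is avoided and the C3 oxygen is masked for the reduction and the radical step.

Step 5
Reactants: 6 ethyl (2E,5R)-5-[(2S)-3,3-dimethyloxiran-2-yl]-3-methyl-5-(triethylsilyloxy)pent-2-enoate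
Product: 7 (2E,5R)-5-[(2S)-3,3-dimethyloxiran-2-yl]-3-methyl-5-(triethylsilyloxy)pent-2-en-1-ol
Conditions: i-Bu2AlH (2.3 equiv), CH2Cl2, −78 °C; aq. KNaC4H4O6 (potassium sodium tartrate)
Reagents that add atoms: none
Why: 1,2-Reduction of the conjugated ester by i-Bu2AlH at low temperature gives the allylic alcohol, while the hindered trisubstituted epoxide and the silyl ether should not react.

Step 6
Reactants: 7 (2E,5R)-5-[(2S)-3,3-dimethyloxiran-2-yl]-3-methyl-5-(triethylsilyloxy)pent-2-en-1-ol
Product: 8 (2E,5R)-5-[(2S)-3,3-dimethyloxiran-2-yl]-3-methyl-5-(triethylsilyloxy)pent-2-en-1-yl acetate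
Conditions: Ac2O, pyridine, DMAP (cat.), CH2Cl2, 0 °C → rt
Reagents that add atoms: acetic anhydride, CC(=O)OC(C)=O
Why: Acetylation of the primary allylic alcohol gives the epoxygeranyl acetate type substrate on which the titanium-mediated cyclisation is established and keeps a free hydroxyl away from the titanium reagent.

Step 7
Reactants: 8 (2E,5R)-5-[(2S)-3,3-dimethyloxiran-2-yl]-3-methyl-5-(triethylsilyloxy)pent-2-en-1-yl acetate
Product: 9 [(1R,3R,4R)-3-hydroxy-2,2-dimethyl-6-methylidene-4-(triethylsilyloxy)cyclohexyl]methyl acetate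
Conditions: Cp2TiCl2 (2.5 equiv), Mn dust (8 equiv), degassed THF, rt, slow addition of 8 at high dilution; aq. NaH2PO4
Reagents that add atoms: none
Why: Cp2TiCl (trivalent titanium), generated in the flask from Cp2TiCl2 and manganese dust, transfers one electron to the epoxide and breaks the C1–O bond homolytically, giving the tertiary C1 radical and a tetravalent-titanium alkoxide on C2 whose C–O bond, and hence configuration, is untouched. The nucleophilic radical adds to C6 of the trisubstituted C5=C6 alkene in a 6-endo-trig closure that forms the C1–C6 bond and the six-membered ring; the tertiary C5 radical is then captured by a second Cp2TiCl and loses a β-hydrogen from the C5 methyl group to leave the exocyclic alkene, and aqueous work-up frees the C2 hydroxyl. The closest known reaction type is the Cp2TiCl-mediated radical cyclisation of epoxypolyprenes, of which the conversion of 6,7-epoxygeranyl acetate into a hydroxy-γ-cyclogeranyl acetate is the direct model. The one new stereocentre, C6, is set by a chair transition state in which the (E)-alkene holds CH2OAc equatorial and cis to the C2 oxygen, and it is removed again in step 10. The step needs 6-endo rather than 5-exo closure, which the substrate secures because attack at C6 gives a tertiary radical whereas attack at the fully substituted C5 would join two quaternary carbons and give a secondary radical; it also needs a strain-free chair, which the threo relation of the C2 and C3 oxygens provides by placing both equatorial. Because no carbocation is formed, the 1,2-hydride shift to a C2 ketone that accompanies acid-promoted epoxide opening has no pathway, and high dilution disfavours reduction of the C1 radical by a second titanium centre.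

Step 8
Reactants: 9 [(1R,3R,4R)-3-hydroxy-2,2-dimethyl-6-methylidene-4-(triethylsilyloxy)cyclohexyl]methyl acetate
Product: 10 [(1R,3R,4R)-3-(tert-butyldimethylsilyloxy)-2,2-dimethyl-6-methylidene-4-(triethylsilyloxy)cyclohexyl]methyl acetate
Conditions: TBSOTf, 2,6-lutidine, CH2Cl2, −78 → 0 °C
Reagents that add atoms: tert-butyldimethylsilyl trifluoromethanesulfonate, CC(C)(C)[Si](C)(C)OS(=O)(=O)C(F)(F)F
Why: The silyl triflate with a hindered pyridine base silylates even the neopentyl-type C2 hydroxyl, and since no alkoxide is formed the neighbouring triethylsilyl group should not migrate; the two oxygens now carry silyl groups of different lability.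

Step 9
Reactants: 10 [(1R,3R,4R)-3-(tert-butyldimethylsilyloxy)-2,2-dimethyl-6-methylidene-4-(triethylsilyloxy)cyclohexyl]methyl acetate
Product: 11 [(1R,3R,4R)-3-(tert-butyldimethylsilyloxy)-2,2-dimethyl-6-methylidene-4-(triethylsilyloxy)cyclohexyl]methanol
Conditions: i-Bu2AlH (2.2 equiv), CH2Cl2, −78 °C; aq. KNaC4H4O6
Reagents that add atoms: none
Why: Reductive cleavage of the acetate by i-Bu2AlH frees the primary alcohol without the basic methanol that could loosen the triethylsilyl ether.

Step 10
Reactants: 11 [(1R,3R,4R)-3-(tert-butyldimethylsilyloxy)-2,2-dimethyl-6-methylidene-4-(triethylsilyloxy)cyclohexyl]methanol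
Product: 13 (4R,5R)-5-(tert-butyldimethylsilyloxy)-2,6,6-trimethyl-4-(triethylsilyloxy)cyclohex-1-ene-1-carbaldehyde, via methylidene aldehyde 12 (not isolated)
Conditions: Dess–Martin periodinane, NaHCO3, CH2Cl2, 0 °C → rt; aq. Na2S2O3/NaHCO3; crude aldehyde, DBU (0.1 equiv), CH2Cl2, −20 → 0 °C
Reagents that add atoms: none
Why: Dess–Martin oxidation gives the β,γ-unsaturated aldehyde, whose acidic α-hydrogen at C6 is removed by the amidine base so that reprotonation of the dienolate at the exocyclic carbon moves the alkene into the conjugated, tetrasubstituted C5=C6 position (the known base-induced change of a γ- or α-cyclocitral into the β-isomer) and erases the C6 stereocentre; catalytic base at low temperature is chosen to avoid loss of the C3 silyloxy group from the extended enolate.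

Step 11
Reactants: 13 (4R,5R)-5-(tert-butyldimethylsilyloxy)-2,6,6-trimethyl-4-(triethylsilyloxy)cyclohex-1-ene-1-carbaldehyde
Product: 14 [(4R,5R)-5-(tert-butyldimethylsilyloxy)-2,6,6-trimethyl-4-(triethylsilyloxy)cyclohex-1-en-1-yl]methanol
Conditions: i-Bu2AlH (1.2 equiv), CH2Cl2, −78 °C; aq. KNaC4H4O6
Reagents that add atoms: none
Why: 1,2-Reduction of the hindered enal by i-Bu2AlH gives the β-cyclogeraniol-type allylic alcohol and leaves both silyl ethers in place.

Step 12
Reactants: 14 [(4R,5R)-5-(tert-butyldimethylsilyloxy)-2,6,6-trimethyl-4-(triethylsilyloxy)cyclohex-1-en-1-yl]methanol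
Product: 16 {[(4R,5R)-5-(tert-butyldimethylsilyloxy)-2,6,6-trimethyl-4-(triethylsilyloxy)cyclohex-1-en-1-yl]methyl}triphenylphosphonium bromide, via allylic bromide 15 (not isolated)
Conditions: CBr4, PPh3, 2,6-lutidine, CH2Cl2, 0 °C; then PPh3 (1.5 equiv), MeCN, rt
Reagents that add atoms: tetrabromomethane (source of the bromide), BrC(Br)(Br)Br; triphenylphosphine, c1ccc(cc1)P(c1ccccc1)c1ccccc1
Why: An Appel bromination under buffered, neutral conditions is followed by substitution of the allylic bromide by triphenylphosphine at the primary carbon; any transposed tertiary bromide would converge on the same primary salt, and the acid-labile triethylsilyl ether is spared.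

Step 13
Reactants: 17 crocetin (8,8'-diapocarotene-8,8'-dioic acid)
Product: 18 dimethyl crocetinate (dimethyl 8,8'-diapocarotene-8,8'-dioate)
Conditions: MeI, K2CO3, DMF, rt, dark
Reagents that add atoms: iodomethane, CI
Why: O-Alkylation of the dicarboxylate gives the soluble diester without acid or heat, so the all-E heptaene should be kept.

Step 14
Reactants: 18 dimethyl crocetinate
Product: 19 8,8'-diapocarotene-8,8'-diol (crocetindiol)
Conditions: i-Bu2AlH (5 equiv), THF/CH2Cl2, −78 → −20 °C; aq. KNaC4H4O6
Reagents that add atoms: none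
Why: i-Bu2AlH reduces both conjugated esters in a 1,2-sense to the bis-allylic diol and does not touch the polyene.

Step 15
Reactants: 19 8,8'-diapocarotene-8,8'-diol
Product: 20 8,8'-diapocarotene-8,8'-dial (crocetindial)
Conditions: activated MnO2, CH2Cl2, rt, dark
Reagents that add atoms: none
Why: MnO2 oxidises allylic alcohols selectively and stops at the conjugated dialdehyde, the C20 centrepiece for the double olefination.

Step 16
Reactants: 16 {[(4R,5R)-5-(tert-butyldimethylsilyloxy)-2,6,6-trimethyl-4-(triethylsilyloxy)cyclohex-1-en-1-yl]methyl}triphenylphosphonium bromide; 20 8,8'-diapocarotene-8,8'-dial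
Product: 22 (all-E,2R,3R,2'R,3'R)-2,2'-bis(tert-butyldimethylsilyloxy)-3,3'-bis(triethylsilyloxy)-β,β-carotene, via phosphonium ylide 21 (not isolated)
Conditions: 16 (2.4 equiv), NaN(SiMe3)2 (2.3 equiv), THF, −78 → 0 °C; 20 in CH2Cl2/THF, −78 °C → rt; then I2 (cat.), heptane, rt, diffuse light
Reagents that add atoms: none
Why: A double Wittig olefination of the dialdehyde with the semi-stabilised allylic ylide forms both C7=C8 bonds and completes the C40 skeleton; the (7E) geometry is favoured because a (7Z) alkene would press the chain against the ring methyl groups, and iodine-catalysed equilibration should convert any hindered Z isomer into the all-E compound.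

Step 17
Reactants: 22 (all-E,2R,3R,2'R,3'R)-2,2'-bis(tert-butyldimethylsilyloxy)-3,3'-bis(triethylsilyloxy)-β,β-carotene
Product: 23 (all-E,2R,3R,2'R,3'R)-2,2'-bis(tert-butyldimethylsilyloxy)-β,β-carotene-3,3'-diol
Conditions: PPTS (0.3 equiv), MeOH/CH2Cl2 (1:2), 0 °C → rt, dark
Reagents that add atoms: none
Why: Mildly acidic methanolysis removes the less hindered triethylsilyl ethers much faster than the neopentyl tert-butyldimethylsilyl ethers, and a polyene with no allylic oxygen should tolerate pyridinium tosylate.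

Step 18
Reactants: 23 (all-E,2R,3R,2'R,3'R)-2,2'-bis(tert-butyldimethylsilyloxy)-β,β-carotene-3,3'-diol
Product: 24 (all-E,2R,3R,2'R,3'R)-2,2'-bis(tert-butyldimethylsilyloxy)-3'-hydroxy-β,β-caroten-3-yl hydrogen sulfate
Conditions: SO3·pyridine (1.0 equiv), pyridine/THF, 0 °C → rt, run to partial conversion; aq. NaHCO3; chromatography (CH2Cl2/MeOH), recovered 23 recycled
Reagents that add atoms: sulfur trioxide–pyridine complex, O=S(=O)([O-])[n+]1ccccc1
Why: O-Sulfation with the sulfur trioxide–amine complex reaches only the two C3 hydroxyls, which are equivalent by C2 symmetry, so sulfation of either gives the same monosulfate; neutral diol, monoanionic product and dianionic disulfate should separate readily by charge.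

Step 19
Reactants: 24 (all-E,2R,3R,2'R,3'R)-2,2'-bis(tert-butyldimethylsilyloxy)-3'-hydroxy-β,β-caroten-3-yl hydrogen sulfate
Product: 25 (all-E,2R,3R,2'R,3'R)-2,2',3'-trihydroxy-β,β-caroten-3-yl hydrogen sulfate (target, CNP0229621.3)
Conditions: Bu4NF (excess), THF, rt → 40 °C, dark, argon; Na+ ion exchange; reversed-phase chromatography
Reagents that add atoms: none
Why: Fluoride-mediated desilylation cleaves both remaining silyl ethers, while the sulfate monoester anion is inert to fluoride and to the weakly basic medium and the absence of acid protects the polyene.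

**Compound list**

1 | ethyl 3-methylbut-2-enoate | CCOC(=O)C=C(C)C | starting material
2 | tert-butyl[(1-ethoxy-3-methylbuta-1,3-dien-1-yl)oxy]dimethylsilane | C=C(C)C=C(OCC)O[Si](C)(C)C(C)(C)C | intermediate
3 | 3-methylbut-2-enal (prenal) | CC(C)=CC=O | starting material
4 | ethyl (2E,5R)-5-hydroxy-3,7-dimethylocta-2,6-dienoate | CCOC(=O)/C=C(C)/C[C@@H](O)C=C(C)C | intermediate
5 | ethyl (2E,5R)-5-[(2S)-3,3-dimethyloxiran-2-yl]-5-hydroxy-3-methylpent-2-enoate | CCOC(=O)/C=C(C)/C[C@@H](O)[C@@H]1OC1(C)C | intermediate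
6 | ethyl (2E,5R)-5-[(2S)-3,3-dimethyloxiran-2-yl]-3-methyl-5-(triethylsilyloxy)pent-2-enoate | CCOC(=O)/C=C(C)/C[C@@H](O[Si](CC)(CC)CC)[C@@H]1OC1(C)C | intermediate
7 | (2E,5R)-5-[(2S)-3,3-dimethyloxiran-2-yl]-3-methyl-5-(triethylsilyloxy)pent-2-en-1-ol | OC/C=C(C)/C[C@@H](O[Si](CC)(CC)CC)[C@@H]1OC1(C)C | intermediate
8 | (2E,5R)-5-[(2S)-3,3-dimethyloxiran-2-yl]-3-methyl-5-(triethylsilyloxy)pent-2-en-1-yl acetate | CC(=O)OC/C=C(C)/C[C@@H](O[Si](CC)(CC)CC)[C@@H]1OC1(C)C | intermediate
9 | [(1R,3R,4R)-3-hydroxy-2,2-dimethyl-6-methylidene-4-(triethylsilyloxy)cyclohexyl]methyl acetate | C=C1C[C@@H](O[Si](CC)(CC)CC)[C@H](O)C(C)(C)[C@@H]1COC(C)=O | intermediate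
10 | [(1R,3R,4R)-3-(tert-butyldimethylsilyloxy)-2,2-dimethyl-6-methylidene-4-(triethylsilyloxy)cyclohexyl]methyl acetate | C=C1C[C@@H](O[Si](CC)(CC)CC)[C@H](O[Si](C)(C)C(C)(C)C)C(C)(C)[C@@H]1COC(C)=O | intermediate
11 | [(1R,3R,4R)-3-(tert-butyldimethylsilyloxy)-2,2-dimethyl-6-methylidene-4-(triethylsilyloxy)cyclohexyl]methanol | C=C1C[C@@H](O[Si](CC)(CC)CC)[C@H](O[Si](C)(C)C(C)(C)C)C(C)(C)[C@@H]1CO | intermediate
12 | (1R,3R,4R)-3-(tert-butyldimethylsilyloxy)-2,2-dimethyl-6-methylidene-4-(triethylsilyloxy)cyclohexane-1-carbaldehyde | C=C1C[C@@H](O[Si](CC)(CC)CC)[C@H](O[Si](C)(C)C(C)(C)C)C(C)(C)[C@@H]1C=O | intermediate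
13 | (4R,5R)-5-(tert-butyldimethylsilyloxy)-2,6,6-trimethyl-4-(triethylsilyloxy)cyclohex-1-ene-1-carbaldehyde | O=CC1=C(C)C[C@@H](O[Si](CC)(CC)CC)[C@H](O[Si](C)(C)C(C)(C)C)C1(C)C | intermediate
14 | [(4R,5R)-5-(tert-butyldimethylsilyloxy)-2,6,6-trimethyl-4-(triethylsilyloxy)cyclohex-1-en-1-yl]methanol | OCC1=C(C)C[C@@H](O[Si](CC)(CC)CC)[C@H](O[Si](C)(C)C(C)(C)C)C1(C)C | intermediate
15 | (4R,5R)-1-(bromomethyl)-5-(tert-butyldimethylsilyloxy)-2,6,6-trimethyl-4-(triethylsilyloxy)cyclohex-1-ene | BrCC1=C(C)C[C@@H](O[Si](CC)(CC)CC)[C@H](O[Si](C)(C)C(C)(C)C)C1(C)C | intermediate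
16 | {[(4R,5R)-5-(tert-butyldimethylsilyloxy)-2,6,6-trimethyl-4-(triethylsilyloxy)cyclohex-1-en-1-yl]methyl}triphenylphosphonium bromide | c1ccc(cc1)[P+](c1ccccc1)(c1ccccc1)CC1=C(C)C[C@@H](O[Si](CC)(CC)CC)[C@H](O[Si](C)(C)C(C)(C)C)C1(C)C.[Br-] | intermediate
17 | crocetin (8,8'-diapocarotene-8,8'-dioic acid) | OC(=O)/C(C)=C/C=C/C(C)=C/C=C/C=C(C)/C=C/C=C(C)/C(=O)O | starting material
18 | dimethyl crocetinate | COC(=O)/C(C)=C/C=C/C(C)=C/C=C/C=C(C)/C=C/C=C(C)/C(=O)OC | intermediate
19 | 8,8'-diapocarotene-8,8'-diol (crocetindiol) | OC/C(C)=C/C=C/C(C)=C/C=C/C=C(C)/C=C/C=C(C)/CO | intermediate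
20 | 8,8'-diapocarotene-8,8'-dial (crocetindial) | O=C/C(C)=C/C=C/C(C)=C/C=C/C=C(C)/C=C/C=C(C)/C=O | intermediate
21 | {[(4R,5R)-5-(tert-butyldimethylsilyloxy)-2,6,6-trimethyl-4-(triethylsilyloxy)cyclohex-1-en-1-yl]methylidene}triphenylphosphorane | c1ccc(cc1)P(c1ccccc1)(c1ccccc1)=CC1=C(C)C[C@@H](O[Si](CC)(CC)CC)[C@H](O[Si](C)(C)C(C)(C)C)C1(C)C | intermediate
22 | (all-E,2R,3R,2'R,3'R)-2,2'-bis(tert-butyldimethylsilyloxy)-3,3'-bis(triethylsilyloxy)-β,β-carotene | CC1=C(/C=C/C(C)=C/C=C/C(C)=C/C=C/C=C(C)/C=C/C=C(C)/C=C/C2=C(C)C[C@@H](O[Si](CC)(CC)CC)[C@H](O[Si](C)(C)C(C)(C)C)C2(C)C)C(C)(C)[C@@H](O[Si](C)(C)C(C)(C)C)[C@H](O[Si](CC)(CC)CC)C1 | intermediate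
23 | (all-E,2R,3R,2'R,3'R)-2,2'-bis(tert-butyldimethylsilyloxy)-β,β-carotene-3,3'-diol | CC1=C(/C=C/C(C)=C/C=C/C(C)=C/C=C/C=C(C)/C=C/C=C(C)/C=C/C2=C(C)C[C@@H](O)[C@H](O[Si](C)(C)C(C)(C)C)C2(C)C)C(C)(C)[C@@H](O[Si](C)(C)C(C)(C)C)[C@H](O)C1 | intermediate
24 | (all-E,2R,3R,2'R,3'R)-2,2'-bis(tert-butyldimethylsilyloxy)-3'-hydroxy-β,β-caroten-3-yl hydrogen sulfate | CC1=C(/C=C/C(C)=C/C=C/C(C)=C/C=C/C=C(C)/C=C/C=C(C)/C=C/C2=C(C)C[C@@H](OS(=O)(=O)O)[C@H](O[Si](C)(C)C(C)(C)C)C2(C)C)C(C)(C)[C@@H](O[Si](C)(C)C(C)(C)C)[C@H](O)C1 | intermediate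
25 | (all-E,2R,3R,2'R,3'R)-2,2',3'-trihydroxy-β,β-caroten-3-yl hydrogen sulfate | CC1=C(/C=C/C(C)=C/C=C/C(C)=C/C=C/C=C(C)/C=C/C=C(C)/C=C/C2=C(C)C[C@@H](OS(=O)(=O)O)[C@H](O)C2(C)C)C(C)(C)[C@@H](O)[C@H](O)C1 | target

**Step count and risks**

Total step count: 19 (steps 1–12 for the ring salt, steps 13–15 for the dialdehyde, steps 16–19 for coupling and endgame).
Longest linear sequence: 16 steps (steps 1–12, then 16–19).

Steps most likely to fail:

Step 10. The extended enolate formed during the base-induced alkene shift can expel the C3 silyloxy group (E1cB), or the shift can stop short of full conjugation. The fallback runs the shift on the free C3 alcohol, a much poorer leaving group. Setting out from 11, the triethylsilyl ether is removed with PPTS in MeOH to give [(1R,3R,4R)-3-(tert-butyldimethylsilyloxy)-4-hydroxy-2,2-dimethyl-6-methylidenecyclohexyl]methanol F2. Its primary hydroxyl is oxidised selectively with TEMPO and PhI(OAc)2 to (1R,3R,4R)-3-(tert-butyldimethylsilyloxy)-4-hydroxy-2,2-dimethyl-6-methylidenecyclohexane-1-carbaldehyde F3. Triethylamine in CH2Cl2 then moves the alkene into conjugation to give (4R,5R)-5-(tert-butyldimethylsilyloxy)-4-hydroxy-2,6,6-trimethylcyclohex-1-ene-1-carbaldehyde F4, and silylation with TESCl and imidazole returns to the route at 13.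

Step 7. The tertiary C1 radical may be reduced by a second titanium centre and lose the titanoxy group (deoxygenation to the diene), or be quenched by hydrogen-atom transfer before the ring closes. The fallback forms the same C1–C6 bond through a cationic epoxy-alkene cyclisation. Setting out from 8, treatment with MeAlCl2 in CH2Cl2 at −78 °C opens the Lewis-acid-bound epoxide at C1 with participation of the C5=C6 alkene, the electron-withdrawing C3 silyloxy group being expected to slow the competing hydride shift to a C2 ketone. Proton loss returns to the route at 9 alongside the endocyclic isomer [(1R,4R,5R)-5-hydroxy-2,6,6-trimethyl-4-(triethylsilyloxy)cyclohex-2-en-1-yl]methyl acetate F1, which is removed by chromatography on AgNO3-impregnated silica.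

Step 16. Addition of the hindered ylide to the dialdehyde may be slow, leaving mono-olefinated material, and the new C7=C8 bonds may form with poor E selectivity. The fallback replaces the phosphorus ylide by a sulfone anion in a double Julia–Kocienski olefination. Setting out from 14, a Mitsunobu reaction with 1-phenyl-1H-tetrazole-5-thiol (PPh3, diisopropyl azodicarboxylate) gives 5-({[(4R,5R)-5-(tert-butyldimethylsilyloxy)-2,6,6-trimethyl-4-(triethylsilyloxy)cyclohex-1-en-1-yl]methyl}sulfanyl)-1-phenyl-1H-tetrazole F5. Buffered oxidation with H2O2 and catalytic (NH4)6Mo7O24 in ethanol gives 5-({[(4R,5R)-5-(tert-butyldimethylsilyloxy)-2,6,6-trimethyl-4-(triethylsilyloxy)cyclohex-1-en-1-yl]methyl}sulfonyl)-1-phenyl-1H-tetrazole F6. Its anion (KN(SiMe3)2, THF, −78 °C) is condensed twice with 20, followed by the same iodine equilibration, and the route is rejoined at 22.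

Further compounds
F1 | step 7 | [(1R,4R,5R)-5-hydroxy-2,6,6-trimethyl-4-(triethylsilyloxy)cyclohex-2-en-1-yl]methyl acetate | CC1=C[C@@H](O[Si](CC)(CC)CC)[C@H](O)C(C)(C)[C@@H]1COC(C)=O
F2 | step 10 | [(1R,3R,4R)-3-(tert-butyldimethylsilyloxy)-4-hydroxy-2,2-dimethyl-6-methylidenecyclohexyl]methanol | C=C1C[C@@H](O)[C@H](O[Si](C)(C)C(C)(C)C)C(C)(C)[C@@H]1CO
F3 | step 10 | (1R,3R,4R)-3-(tert-butyldimethylsilyloxy)-4-hydroxy-2,2-dimethyl-6-methylidenecyclohexane-1-carbaldehyde | C=C1C[C@@H](O)[C@H](O[Si](C)(C)C(C)(C)C)C(C)(C)[C@@H]1C=O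
F4 | step 10 | (4R,5R)-5-(tert-butyldimethylsilyloxy)-4-hydroxy-2,6,6-trimethylcyclohex-1-ene-1-carbaldehyde | O=CC1=C(C)C[C@@H](O)[C@H](O[Si](C)(C)C(C)(C)C)C1(C)C
F5 | step 16 | 5-({[(4R,5R)-5-(tert-butyldimethylsilyloxy)-2,6,6-trimethyl-4-(triethylsilyloxy)cyclohex-1-en-1-yl]methyl}sulfanyl)-1-phenyl-1H-tetrazole | c1ccccc1-n1nnnc1SCC1=C(C)C[C@@H](O[Si](CC)(CC)CC)[C@H](O[Si](C)(C)C(C)(C)C)C1(C)C
F6 | step 16 | 5-({[(4R,5R)-5-(tert-butyldimethylsilyloxy)-2,6,6-trimethyl-4-(triethylsilyloxy)cyclohex-1-en-1-yl]methyl}sulfonyl)-1-phenyl-1H-tetrazole | c1ccccc1-n1nnnc1S(=O)(=O)CC1=C(C)C[C@@H](O[Si](CC)(CC)CC)[C@H](O[Si](C)(C)C(C)(C)C)C1(C)C
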